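**Plan**

1. Numbering: C1 ketone, C2=C3, C4(Me)=C5, C6 (lactone O), C7, C8 (ester O), C9 (OH), C10 (Me, furanone O), C11 (OH), C12 lactone C=O, C13 CH2Cl. The enabling feature is the 3-alkoxy-2,4-dienone C1(=O)–C2=C3(O–C10)–C4(Me)=C5 shared by the furanone and the ten-membered carbocycle, the retron of an enone plus a C10–O–C≡C–CH3 ynol ether.
2. Cuts, in order: C8–O angelate and C13–Cl (back to a C11/C13 spiro-epoxide); C2–C3 and C4–C5 with C2–C5 re-formed (ten- to eight-membered ring, furanone opened to the C10 1-propynyl ether); the alkynyl ether back to a dichlorovinyl ether; C2=C5 (metathesis); C12–O6, C11–O, C5=CH2, C6–O, C7–C11 and C10–CH3.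
3. Forward: the C7–C10 chain comes from diethyl L-tartrate; C10 and the C1 vinyl carbinol are added, then C11–C13 by cuprate addition, then the C6 carbinol, the epoxide and a five-membered lactol; the eight-membered ring closes by metathesis; light then gentle warming make furanone and ten-membered ring together; ester and chloride come last.
4. Stereochemistry: C8 and C9 from L-tartrate; C10 by chelation-controlled methyl addition; C7 by anti cuprate addition next to C8; C6 by hydroxylation of a six-membered lactone anti to the C7 side chain; C11 by Sharpless epoxidation; the C2=C3 and C4=C5 geometries by the five-membered tether and conrotatory ring opening.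
5. Abbreviations: PMB = 4-methoxybenzyl, DMB = 3,4-dimethoxybenzyl, TBS = tert-butyldimethylsilyl, TES = triethylsilyl; locants C1–C13 are used for all intermediates.

Key step: step 27

Remark: the acetal carbon of 4–11, the C1 carbinol of 10–33 and the lactol carbon C12 of 27–33 are carried as epimer mixtures; all are removed or made planar before step 27, so their SMILES carry no descriptor.

Step 1
Reactants: 1 diethyl L-tartrate
Product: 2 diethyl (2R,3R)-2-hydroxy-3-[(4-methoxybenzyl)oxy]butanedioate
Conditions: PMBCl (1.05 equiv), Ag2O, CH2Cl2, rt, dark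
Reagents that add atoms: 4-methoxybenzyl chloride COc1ccc(CCl)cc1
Why: Ag2O-mediated Williamson mono-etherification of a C2-symmetric diol, in which either hydroxyl gives the same compound and the first ether slows the second alkylation, tells the future C9 oxygen (PMB) from the future C8 oxygen without touching a stereocentre.

Step 2
Reactants: 2 mono-PMB tartrate
Product: 3 ethyl (2R,3S)-3,4-dihydroxy-2-[(4-methoxybenzyl)oxy]butanoate
Conditions: BH3·SMe2, NaBH4 (5 mol%), THF, 0 °C → rt; MeOH
Reagents that add atoms: none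
Why: Hydroxyl-directed borane reduction of an α-hydroxy ester, in which the free hydroxyl forms an alkoxyborane that delivers hydride only to the neighbouring ester, leaves the ester next to the PMB ether (future C10) intact.

Step 3
Reactants: 3 diol ester
Product: 4 ethyl (2R)-2-[(4S)-2-(3,4-dimethoxyphenyl)-1,3-dioxolan-4-yl]-2-[(4-methoxybenzyl)oxy]acetate
Conditions: 3,4-(MeO)2C6H3CH(OMe)2, camphorsulfonic acid (cat.), CH2Cl2, rt
Reagents that add atoms: 3,4-dimethoxybenzaldehyde dimethyl acetal COC(OC)c1ccc(OC)c(OC)c1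
Why: Acid-catalysed transacetalisation gives the five-membered arylidene acetal of the 1,2-diol, a mask for O7/O8 that carries no migrating silyl group and can later be opened regioselectively.

Step 4
Reactants: 4 acetal ester
Product: 5 (2R)-2-[(4S)-2-(3,4-dimethoxyphenyl)-1,3-dioxolan-4-yl]-N-methoxy-2-[(4-methoxybenzyl)oxy]-N-methylacetamide
Conditions: MeNHOMe·HCl, i-PrMgCl, THF, −20 °C
Reagents that add atoms: N,O-dimethylhydroxylamine hydrochloride Cl.CNOC
Why: Aminolysis of the ester by the magnesium amide of N,O-dimethylhydroxylamine (Weinreb amide formation) runs at low temperature and should not epimerise the α-alkoxy centre C9.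

Step 5
Reactants: 5 Weinreb amide
Product: 6 (4R)-4-[(4S)-2-(3,4-dimethoxyphenyl)-1,3-dioxolan-4-yl]-4-[(4-methoxybenzyl)oxy]but-1-en-3-one
Conditions: CH2=CHMgBr, THF, −78 → 0 °C; inverse quench into cold aq. HCl
Reagents that add atoms: vinylmagnesium bromide C=C[Mg]Br
Why: Weinreb ketone synthesis, in which the chelated tetrahedral adduct prevents over-addition and releases the vinyl ketone only in the cold acidic quench that also keeps the liberated amine from adding to the enone.

Step 6
Reactants: 6 vinyl ketone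
Product: 7 (3S,4R)-4-[(4S)-2-(3,4-dimethoxyphenyl)-1,3-dioxolan-4-yl]-4-[(4-methoxybenzyl)oxy]-3-methylbut-1-en-3-ol
Conditions: MeMgBr, THF, −78 °C; aq. NH4Cl
Reagents that add atoms: methylmagnesium bromide C[Mg]Br
Why: Chelation-controlled (Cram chelate) 1,2-addition of a Grignard reagent to an α-alkoxy ketone, with magnesium bridging the carbonyl and C9–OPMB oxygens and methyl entering from the side of the C9 hydrogen, sets C10 with its oxygen syn to the C9 oxygen as in the target.

Step 7
Reactants: 7 tertiary allylic alcohol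
Product: 8 (E)-1,2-dichlorovinyl ether of 7 at the C10 oxygen
Conditions: KH, THF, 0 °C; Cl2C=CHCl, −40 °C → rt
Reagents that add atoms: trichloroethylene ClC=C(Cl)Cl
Why: Alkoxide addition to dichloroacetylene generated in the flask from trichloroethylene (the dichlorovinyl ether route to alkynyl ethers) gives the (E)-ether by anti addition, and it is done here because the only neighbours of the tertiary alkoxide are a benzyl-type ether and an acetal that cannot migrate.

Step 8
Reactants: 8 dichlorovinyl ether
Product: 9 C1 aldehyde (formyl group on C10 in place of the vinyl group)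
Conditions: OsO4 (2 mol%), NaIO4, 2,6-lutidine, dioxane–H2O, rt
Reagents that add atoms: sodium periodate [Na+].[O-]I(=O)(=O)=O
Why: Lemieux–Johnson oxidative cleavage, in which electrophilic OsO4 dihydroxylates the monosubstituted vinyl group far faster than the chlorine-deactivated enol ether and periodate cleaves the diol, also removes the allyl vinyl ether motif of 8 before it can rearrange.

Step 9
Reactants: 9 aldehyde
Product: 10 C1 allylic alcohol (C1 epimers)
Conditions: CH2=CHMgBr, THF, −78 °C; aq. NH4Cl
Reagents that add atoms: vinylmagnesium bromide C=C[Mg]Br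
Why: Grignard 1,2-addition to a non-enolisable α-alkoxy aldehyde installs C2 and one metathesis alkene, and the new C1 carbinol centre needs no control because it becomes the ketone in step 26.

Step 10
Reactants: 10 allylic alcohol
Product: 11 C1 TBS ether
Conditions: TBSOTf, 2,6-lutidine, CH2Cl2, −78 °C
Reagents that add atoms: tert-butyldimethylsilyl triflate CC(C)(C)[Si](C)(C)OS(=O)(=O)C(F)(F)F
Why: Silyl triflate silylation of a hindered secondary alcohol at −78 °C is fast enough to spare the arylidene acetal and gives an ether that should survive the acidic and basic steps up to step 25.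

Step 11
Reactants: 11 silyl ether
Product: 12 primary C7 alcohol with C8–ODMB
Conditions: i-Bu2AlH, CH2Cl2, −78 → 0 °C; aq. Rochelle salt
Reagents that add atoms: none
Why: Reductive acetal opening, in which aluminium binds the less hindered primary oxygen and hydride is delivered to the oxocarbenium ion, leaves the DMB ether on the secondary C8 oxygen and frees the primary alcohol.

Step 12
Reactants: 12 primary alcohol
Product: 13 C7 aldehyde
Conditions: Dess–Martin periodinane, NaHCO3, CH2Cl2, 0 °C → rt
Reagents that add atoms: none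
Why: Dess–Martin oxidation under buffered conditions gives the α-alkoxy aldehyde without epimerising C8, and the aldehyde is used at once.

Step 13
Reactants: 13 aldehyde
Product: 14 ethyl (E)-enoate (C5 ester with C6=C7)
Conditions: (EtO)2P(O)CH2CO2Et, LiCl, DBU, MeCN, 0 °C → rt
Reagents that add atoms: triethyl phosphonoacetate CCOC(=O)CP(=O)(OCC)OCC
Why: Horner–Wadsworth–Emmons olefination under Masamune–Roush conditions gives the (E)-enoate with an amine base too weak to epimerise C8 or to dehydrochlorinate the dichlorovinyl ether.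

Step 14
Reactants: 15 2-bromoprop-2-en-1-ol
Product: 16 [(2-bromoprop-2-en-1-yl)oxy](tert-butyl)dimethylsilane
Conditions: TBSCl, imidazole, DMF, rt
Reagents that add atoms: tert-butyldimethylsilyl chloride CC(C)(C)[Si](C)(C)Cl
Why: Imidazole-promoted silylation of a primary allylic alcohol protects the hydroxyl of the C11–C13 building block for the halogen–lithium exchange.

Step 15
Reactants: 14 (E)-enoate; 16 bromoallyl silyl ether
Product: 19 ethyl ester conjugate adduct bearing the 3-(TBS-oxy)prop-1-en-2-yl group at C7, via vinyllithium 17 (not isolated), via silyl ketene acetal 18 (not isolated)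
Conditions: 16, t-BuLi (2 equiv), Et2O, −78 °C; CuI (0.5 equiv), −40 °C; then 14, Me3SiCl, THF, −78 °C; aq. NH4Cl
Reagents that add atoms: none
Why: Conjugate addition of a lithium diorganocuprate accelerated by Me3SiCl to a γ-alkoxy (E)-enoate follows the modified Felkin–Anh model, the nucleophile entering anti to the C8–O bond, which sets C7 with C11 anti to the C8 oxygen.

Step 16
Reactants: 19 conjugate adduct
Product: 21 six-membered lactone (C5 carbonyl closed on O12; exocyclic C11=C13), via hydroxy ester 20 (not isolated)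
Conditions: PPTS, MeOH, rt; then PPTS, toluene, 60 °C
Reagents that add atoms: none
Why: Acidic methanolysis removes the primary allylic TBS ether much faster than the hindered secondary one at C1, and the freed δ-hydroxy ester lactonises by acid-catalysed transesterification to the ring needed for cyclic control at C6.

Step 17
Reactants: 21 lactone
Product: 23 C6-hydroxy lactone, via ketene silyl acetal 22 (not isolated)
Conditions: Me3SiOTf, Et3N, CH2Cl2, 0 °C; then dimethyldioxirane, acetone, −78 °C; aq. citric acid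
Reagents that add atoms: dimethyldioxirane CC1(C)OO1
Why: Rubottom oxidation of the cyclic ketene silyl acetal, made by soft enolisation because an amide base could attack the dichlorovinyl ether, places oxygen anti to the pseudo-axial C7 side chain, so that the C6 hydroxyl is trans to it on the ring as the target requires.

Step 18
Reactants: 23 hydroxy lactone
Product: 24 six-membered lactol (C5 epimers)
Conditions: i-Bu2AlH, CH2Cl2, −78 °C; aq. Rochelle salt
Reagents that add atoms: none
Why: Partial reduction of a lactone by i-Bu2AlH at −78 °C stops at the tetrahedral aluminium hemiacetal, which gives the lactol on work-up.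

Step 19
Reactants: 24 lactol
Product: 25 diol (C6 carbinol bearing the C5=CH2 vinyl group; C12 primary allylic alcohol)
Conditions: Ph3PCH3Br, KN(SiMe3)2, THF, 0 °C; then 24, 0 °C → rt
Reagents that add atoms: methyltriphenylphosphonium bromide C[P+](c1ccccc1)(c1ccccc1)c1ccccc1.[Br-]
Why: Wittig methylenation of the open hydroxy-aldehyde form of the lactol installs the second metathesis alkene and frees the C12 allylic alcohol, the C6 alkoxide shielding the α-centre from epimerisation.

Step 20
Reactants: 25 diol
Product: 26 epoxy diol (C11/C13 oxirane; C12 CH2OH)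
Conditions: Ti(OiPr)4 (20 mol%), D-(−)-diethyl tartrate (25 mol%), t-BuOOH, 4 Å sieves, CH2Cl2, −20 °C
Reagents that add atoms: tert-butyl hydroperoxide CC(C)(C)OO
Why: Sharpless asymmetric epoxidation epoxidises the 2-substituted primary allylic alcohol far faster than the secondary vinyl carbinol at C6, and D-(−)-diethyl tartrate delivers oxygen under reagent control to the face of C11=C13 that gives the C11 configuration of the target.

Step 21
Reactants: 26 epoxy diol
Product: 27 five-membered lactol (O6–C12; C12 epimers) with spiro-epoxide at C11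
Conditions: TEMPO (10 mol%), PhI(OAc)2 (1.1 equiv), CH2Cl2, 0 °C
Reagents that add atoms: none
Why: Oxoammonium (TEMPO) oxidation is selective for the primary alcohol, the aldehyde is trapped by the C6 hydroxyl as the lactol, and the limited amount of oxidant is meant to stop there.

Step 22
Reactants: 27 lactol
Product: 28 lactol TES ether (acyclic diene)
Conditions: Et3SiCl, imidazole, CH2Cl2, 0 °C
Reagents that add atoms: chlorotriethylsilane CC[Si](Cl)(CC)CC
Why: Silylation of the lactol hydroxyl gives a mixed silyl acetal that keeps C12 non-electrophilic during the organolithium step and is later removed by fluoride.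

Step 23
Reactants: 28 diene
Product: 29 lactol-fused cyclooct-2-ene (C2=C5 cis)
Conditions: second-generation Grubbs catalyst (10 mol%), toluene (2 mM), 80 °C
Reagents that add atoms: none
Why: Ring-closing metathesis of two monosubstituted allylic-ether alkenes is helped by the cis-fused lactol that holds C5 near C2, the eight-membered ring can hold the new double bond only cis, and the trisubstituted dichlorovinyl ether is too hindered and electron-poor to engage the ruthenium carbene.

Step 24
Reactants: 29 cyclooctene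
Product: 32 C10 1-propynyl ether of the cyclooctene, via chloroethynyl ether 30 (not isolated), via lithioethynyl ether 31 (not isolated)
Conditions: n-BuLi (2.5 equiv), THF, −78 → −40 °C; then MeI, DMPU, −78 → −20 °C
Reagents that add atoms: iodomethane CI
Why: In this dichlorovinyl-ether route to alkynyl ethers n-BuLi dehydrochlorinates to the chloroalkyne, chlorine–lithium exchange gives the lithium alkoxyacetylide and C-methylation gives the propynyl ether, while silyl acetal, silyl ether, benzyl-type ethers and the epoxide should be inert at these temperatures.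

Step 25
Reactants: 32 propynyl ether
Product: 33 diol (C1 allylic alcohol and C12 lactol)
Conditions: Bu4NF, THF, 0 °C → rt; aq. NH4Cl
Reagents that add atoms: none
Why: Fluoride-induced desilylation cleaves the silyl acetal and the TBS ether under non-acidic conditions that the acid- and heat-sensitive alkynyl ether tolerates.

Step 26
Reactants: 33 diol
Product: 34 lactone-fused cyclooct-2-enone C10 1-propynyl ether (C8–ODMB/C9–OPMB/spiro-epoxy lactone)
Conditions: Dess–Martin periodinane, NaHCO3, CH2Cl2, 0 °C; filtration through Et3N-deactivated silica, used cold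
Reagents that add atoms: none
Why: Buffered Dess–Martin oxidation converts the allylic alcohol into the cis-enone and the lactol into the γ-lactone in one operation, erasing the C1 and C12 epimer mixtures without acid that would hydrate the ynol ether.

Step 27
Reactants: 34 cyclooctenone propynyl ether
Product: 36 furanone-bridged ten-membered core (C8–ODMB/C9–OPMB/spiro-epoxy lactone), via cyclobutene 35 (not isolated)
Conditions: hν (366 nm), degassed CH2Cl2 (2 mM), −60 °C; then dark, −60 → 25 °C
Reagents that add atoms: none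
Why: Proposed new method: n→π* excitation of the cis-cyclooctenone at a wavelength where nothing else absorbs gives the triplet enone, whose α-carbon C2 bonds to the oxygen-bearing alkyne carbon C3 in a 1,5 closure that is already the furanone ring, and the triplet 1,4-diradical then closes C4–C5 on the same face to the cis-fused cyclobutene 35, which on warming in the dark opens by conrotatory 4π cleavage of C2–C5, because it is a strained push–pull cyclobutene (alkoxy on C3, acyl on C2, double bond at a ring fusion). The closest known reaction type is the intramolecular enone–alkyne [2+2] photocycloaddition followed by thermal cyclobutene opening used as a two-carbon ring expansion, together with ground-state [2+2] additions of ynol ethers and ynamines to enones; new are the ynol-ether tether and the densely oxygenated medium ring. Ring closures: the furanone by 5-exo-dig attack of C2 on the alkyne (rule of five), the cyclobutene by recombination of the 1,4-diradical, and the ten-membered carbocycle not by cyclisation but by electrocyclic expansion of the eight-membered ring. The two transient stereocentres C2 and C5 are set by the C10–O tether, which delivers the alkyne to the enone face cis to the C10 oxygen, and both are erased in the opening; the alkene geometries follow from conrotation, since C1 is tied to the C3 oxygen through the five-membered ring and must turn outward, so C6 turns inward and C4=C5 emerges with C3 and C6 cis as in the target. The step needs straight (C2–C3/C4–C5) rather than crossed addition, which the three-atom C1–C10–O tether secures, and it needs cycloaddition to outrun E/Z isomerisation of the enone and retro-ene loss of ketene from the tertiary alkynyl ether, for which the cis-fused lactone (little room for a trans-cyclooctenone) and irradiation at −60 °C are relied on, while warming only after the lamp is off keeps the light-absorbing dienone out of the photolysis.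

Step 28
Reactants: 36 core
Product: 37 C8 alcohol
Conditions: DDQ (1.2 equiv), CH2Cl2–pH 7 buffer, 0 °C
Reagents that add atoms: none
Why: Oxidative benzyl-ether cleavage by DDQ (electron transfer, then hydrolysis of the oxocarbenium ion) removes the more electron-rich 3,4-dimethoxybenzyl ether selectively in the presence of the PMB ether, freeing only the C8 hydroxyl.

Step 29
Reactants: 37 C8 alcohol; 38 angelic acid
Product: 40 C8 angelate, via mixed anhydride 39 (not isolated)
Conditions: 38, 2,4,6-Cl3C6H2COCl, Et3N, toluene, rt; then 37, DMAP, rt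
Reagents that add atoms: none
Why: Yamaguchi esterification through the mixed anhydride acylates the hindered secondary alcohol under mild DMAP catalysis, conditions under which the (Z)-geometry of angelates is normally kept.

Step 30
Reactants: 40 angelate
Product: 41 C9 alcohol (C8 angelate with C11/C13 epoxide)
Conditions: DDQ (2 equiv), CH2Cl2–pH 7 buffer, rt
Reagents that add atoms: none
Why: DDQ cleavage of the PMB ether under buffered two-phase conditions frees the C9 hydroxyl and should not affect the angelate, the electron-poor dienone or the epoxide.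

Step 31
Reactants: 41 epoxide
Product: 42 CNP0272644.1
Conditions: HCl (1 M in Et2O, 1.5 equiv), CH2Cl2, −20 → 0 °C
Reagents that add atoms: hydrogen chloride Cl
Why: Acid-mediated epoxide opening to the chlorohydrin proceeds by SN2 attack of chloride on the primary C13 carbon, the tertiary carbon being deactivated by the lactone carbonyl, so C11 keeps its configuration and carries the hydroxyl.

**Compound list**

1 | diethyl L-tartrate, diethyl (2R,3R)-2,3-dihydroxybutanedioate | CCOC(=O)[C@H](O)[C@@H](O)C(=O)OCC | starting material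
2 | diethyl (2R,3R)-2-hydroxy-3-[(4-methoxybenzyl)oxy]butanedioate | CCOC(=O)[C@H](OCc1ccc(OC)cc1)[C@@H](O)C(=O)OCC | intermediate
3 | ethyl (2R,3S)-3,4-dihydroxy-2-[(4-methoxybenzyl)oxy]butanoate | CCOC(=O)[C@H](OCc1ccc(OC)cc1)[C@@H](O)CO | intermediate
4 | ethyl (2R)-2-[(4S)-2-(3,4-dimethoxyphenyl)-1,3-dioxolan-4-yl]-2-[(4-methoxybenzyl)oxy]acetate (acetal epimers) | CCOC(=O)[C@H](OCc1ccc(OC)cc1)[C@@H]1COC(c2ccc(OC)c(OC)c2)O1 | intermediate
5 | (2R)-2-[(4S)-2-(3,4-dimethoxyphenyl)-1,3-dioxolan-4-yl]-N-methoxy-2-[(4-methoxybenzyl)oxy]-N-methylacetamide | CON(C)C(=O)[C@H](OCc1ccc(OC)cc1)[C@@H]1COC(c2ccc(OC)c(OC)c2)O1 | intermediate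
6 | (4R)-4-[(4S)-2-(3,4-dimethoxyphenyl)-1,3-dioxolan-4-yl]-4-[(4-methoxybenzyl)oxy]but-1-en-3-one | C=CC(=O)[C@H](OCc1ccc(OC)cc1)[C@@H]1COC(c2ccc(OC)c(OC)c2)O1 | intermediate
7 | (3S,4R)-4-[(4S)-2-(3,4-dimethoxyphenyl)-1,3-dioxolan-4-yl]-4-[(4-methoxybenzyl)oxy]-3-methylbut-1-en-3-ol (C10 tertiary alcohol) | C=C[C@](C)(O)[C@H](OCc1ccc(OC)cc1)[C@@H]1COC(c2ccc(OC)c(OC)c2)O1 | intermediate
8 | (E)-1,2-dichlorovinyl ether of 7 at the tertiary C10 oxygen | C=C[C@](C)(O/C(Cl)=C\Cl)[C@H](OCc1ccc(OC)cc1)[C@@H]1COC(c2ccc(OC)c(OC)c2)O1 | intermediate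
9 | C1 aldehyde (vinyl group of 8 cleaved to CHO on C10) | O=C[C@](C)(O/C(Cl)=C\Cl)[C@H](OCc1ccc(OC)cc1)[C@@H]1COC(c2ccc(OC)c(OC)c2)O1 | intermediate
10 | C1 allylic alcohol from vinyl addition to 9 (C1 epimers) | C=CC(O)[C@](C)(O/C(Cl)=C\Cl)[C@H](OCc1ccc(OC)cc1)[C@@H]1COC(c2ccc(OC)c(OC)c2)O1 | intermediate
11 | C1 TBS ether of 10 | C=CC(O[Si](C)(C)C(C)(C)C)[C@](C)(O/C(Cl)=C\Cl)[C@H](OCc1ccc(OC)cc1)[C@@H]1COC(c2ccc(OC)c(OC)c2)O1 | intermediate
12 | primary C7 alcohol with C8–ODMB and C9–OPMB (acetal opened) | C=CC(O[Si](C)(C)C(C)(C)C)[C@](C)(O/C(Cl)=C\Cl)[C@H](OCc1ccc(OC)cc1)[C@@H](OCc1ccc(OC)c(OC)c1)CO | intermediate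
13 | C7 aldehyde of 12 | C=CC(O[Si](C)(C)C(C)(C)C)[C@](C)(O/C(Cl)=C\Cl)[C@H](OCc1ccc(OC)cc1)[C@@H](OCc1ccc(OC)c(OC)c1)C=O | intermediate
14 | ethyl (E)-enoate (C5 ester, C6=C7) | C=CC(O[Si](C)(C)C(C)(C)C)[C@](C)(O/C(Cl)=C\Cl)[C@H](OCc1ccc(OC)cc1)[C@@H](OCc1ccc(OC)c(OC)c1)/C=C/C(=O)OCC | intermediate
15 | 2-bromoprop-2-en-1-ol | OCC(Br)=C | starting material
16 | [(2-bromoprop-2-en-1-yl)oxy](tert-butyl)dimethylsilane | C=C(Br)CO[Si](C)(C)C(C)(C)C | intermediate
17 | 3-(tert-butyldimethylsilyloxy)prop-1-en-2-yllithium | [Li]C(=C)CO[Si](C)(C)C(C)(C)C | intermediate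
18 | ethyl trimethylsilyl ketene acetal of 19 | C=CC(O[Si](C)(C)C(C)(C)C)[C@](C)(O/C(Cl)=C\Cl)[C@H](OCc1ccc(OC)cc1)[C@@H](OCc1ccc(OC)c(OC)c1)[C@@H](C(=C)CO[Si](C)(C)C(C)(C)C)C=C(OCC)O[Si](C)(C)C | intermediate
19 | ethyl ester with C7 bearing the 3-(TBS-oxy)prop-1-en-2-yl group (C11=C13H2, C12H2OTBS) | C=CC(O[Si](C)(C)C(C)(C)C)[C@](C)(O/C(Cl)=C\Cl)[C@H](OCc1ccc(OC)cc1)[C@@H](OCc1ccc(OC)c(OC)c1)[C@@H](C(=C)CO[Si](C)(C)C(C)(C)C)CC(=O)OCC | intermediate
20 | C12 hydroxy ester (primary silyl ether of 19 removed) | C=CC(O[Si](C)(C)C(C)(C)C)[C@](C)(O/C(Cl)=C\Cl)[C@H](OCc1ccc(OC)cc1)[C@@H](OCc1ccc(OC)c(OC)c1)[C@@H](C(=C)CO)CC(=O)OCC | intermediate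
21 | six-membered lactone (5-methylidene-tetrahydropyran-2-one; C8–C10 chain on ring carbon C7) | C=CC(O[Si](C)(C)C(C)(C)C)[C@](C)(O/C(Cl)=C\Cl)[C@H](OCc1ccc(OC)cc1)[C@@H](OCc1ccc(OC)c(OC)c1)[C@@H]1CC(=O)OCC1=C | intermediate
22 | cyclic trimethylsilyl ketene acetal of 21 | C=CC(O[Si](C)(C)C(C)(C)C)[C@](C)(O/C(Cl)=C\Cl)[C@H](OCc1ccc(OC)cc1)[C@@H](OCc1ccc(OC)c(OC)c1)[C@@H]1C=C(O[Si](C)(C)C)OCC1=C | intermediate
23 | C6-hydroxy lactone (hydroxyl trans to the C7 side chain) | C=CC(O[Si](C)(C)C(C)(C)C)[C@](C)(O/C(Cl)=C\Cl)[C@H](OCc1ccc(OC)cc1)[C@@H](OCc1ccc(OC)c(OC)c1)[C@@H]1[C@@H](O)C(=O)OCC1=C | intermediate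
24 | six-membered lactol of 23 (C5 epimers) | C=CC(O[Si](C)(C)C(C)(C)C)[C@](C)(O/C(Cl)=C\Cl)[C@H](OCc1ccc(OC)cc1)[C@@H](OCc1ccc(OC)c(OC)c1)[C@@H]1[C@@H](O)C(O)OCC1=C | intermediate
25 | diol: C6 vinyl carbinol and C12 primary allylic alcohol (C11=C13H2) | C=CC(O[Si](C)(C)C(C)(C)C)[C@](C)(O/C(Cl)=C\Cl)[C@H](OCc1ccc(OC)cc1)[C@@H](OCc1ccc(OC)c(OC)c1)[C@@H](C(=C)CO)[C@@H](O)C=C | intermediate
26 | epoxy diol: C11/C13 oxirane bearing the C12 hydroxymethyl group | C=CC(O[Si](C)(C)C(C)(C)C)[C@](C)(O/C(Cl)=C\Cl)[C@H](OCc1ccc(OC)cc1)[C@@H](OCc1ccc(OC)c(OC)c1)[C@@H]([C@@]1(CO)CO1)[C@@H](O)C=C | intermediate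
27 | five-membered lactol (O6–C12H(OH)) spiro-fused to the C11/C13 oxirane (C12 epimers) | C=CC(O[Si](C)(C)C(C)(C)C)[C@](C)(O/C(Cl)=C\Cl)[C@H](OCc1ccc(OC)cc1)[C@@H](OCc1ccc(OC)c(OC)c1)[C@@H]2[C@H](C=C)OC(O)[C@@]23CO3 | intermediate
28 | TES ether of lactol 27 (metathesis diene) | C=CC(O[Si](C)(C)C(C)(C)C)[C@](C)(O/C(Cl)=C\Cl)[C@H](OCc1ccc(OC)cc1)[C@@H](OCc1ccc(OC)c(OC)c1)[C@@H]2[C@H](C=C)OC(O[Si](CC)(CC)CC)[C@@]23CO3 | intermediate
29 | lactol-fused cyclooct-2-ene with C1–OTBS and C10 dichlorovinyl ether | O(Cc1ccc(OC)c(OC)c1)[C@H]1[C@@H]2[C@H](/C=C\C(O[Si](C)(C)C(C)(C)C)[C@](C)(O/C(Cl)=C\Cl)[C@@H]1OCc1ccc(OC)cc1)OC(O[Si](CC)(CC)CC)[C@@]23CO3 | intermediate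
30 | C10 chloroethynyl ether of the cyclooctene | O(Cc1ccc(OC)c(OC)c1)[C@H]1[C@@H]2[C@H](/C=C\C(O[Si](C)(C)C(C)(C)C)[C@](C)(OC#CCl)[C@@H]1OCc1ccc(OC)cc1)OC(O[Si](CC)(CC)CC)[C@@]23CO3 | intermediate
31 | C10 lithioethynyl ether of the cyclooctene | O(Cc1ccc(OC)c(OC)c1)[C@H]1[C@@H]2[C@H](/C=C\C(O[Si](C)(C)C(C)(C)C)[C@](C)(OC#C[Li])[C@@H]1OCc1ccc(OC)cc1)OC(O[Si](CC)(CC)CC)[C@@]23CO3 | intermediate
32 | C10 1-propynyl ether of the cyclooctene | O(Cc1ccc(OC)c(OC)c1)[C@H]1[C@@H]2[C@H](/C=C\C(O[Si](C)(C)C(C)(C)C)[C@](C)(OC#CC)[C@@H]1OCc1ccc(OC)cc1)OC(O[Si](CC)(CC)CC)[C@@]23CO3 | intermediate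
33 | diol: C1 allylic alcohol and C12 lactol, C10 1-propynyl ether | O(Cc1ccc(OC)c(OC)c1)[C@H]1[C@@H]2[C@H](/C=C\C(O)[C@](C)(OC#CC)[C@@H]1OCc1ccc(OC)cc1)OC(O)[C@@]23CO3 | intermediate
34 | lactone-fused cyclooct-2-enone C10 1-propynyl ether (C8–ODMB, C9–OPMB, C11/C13 spiro-epoxide) | O(Cc1ccc(OC)c(OC)c1)[C@H]1[C@@H]2[C@H](/C=C\C(=O)[C@](C)(OC#CC)[C@@H]1OCc1ccc(OC)cc1)OC(=O)[C@@]23CO3 | intermediate
35 | cis-fused cyclobutene photoadduct (C2–C3 and C4–C5 formed, C3=C4) | O(Cc1ccc(OC)c(OC)c1)[C@H]1[C@@H]2[C@H]([C@@H]4C(C)=C5O[C@@](C)(C(=O)[C@H]45)[C@@H]1OCc1ccc(OC)cc1)OC(=O)[C@@]23CO3 | intermediate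
36 | furanone-bridged ten-membered core (C8–ODMB, C9–OPMB, C11/C13 spiro-epoxy lactone) | O(Cc1ccc(OC)c(OC)c1)[C@H]1[C@@H]2[C@H](/C=C(/C)C3=CC(=O)[C@](C)(O3)[C@@H]1OCc1ccc(OC)cc1)OC(=O)[C@@]24CO4 | intermediate
37 | C8 alcohol of the core (C9–OPMB, epoxide) | O[C@H]1[C@@H]2[C@H](/C=C(/C)C3=CC(=O)[C@](C)(O3)[C@@H]1OCc1ccc(OC)cc1)OC(=O)[C@@]24CO4 | intermediate
38 | angelic acid, (Z)-2-methylbut-2-enoic acid | C/C=C(/C)C(=O)O | starting material
39 | angelic 2,4,6-trichlorobenzoic anhydride | C/C=C(/C)C(=O)OC(=O)c1c(Cl)cc(Cl)cc1Cl | intermediate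
40 | C8 angelate (C9–OPMB, epoxide) | C/C=C(/C)C(=O)O[C@H]1[C@@H]2[C@H](/C=C(/C)C3=CC(=O)[C@](C)(O3)[C@@H]1OCc1ccc(OC)cc1)OC(=O)[C@@]24CO4 | intermediate
41 | C9 alcohol (C8 angelate, C11/C13 spiro-epoxide) | C/C=C(/C)C(=O)O[C@H]1[C@@H]2[C@H](/C=C(/C)C3=CC(=O)[C@](C)(O3)[C@@H]1O)OC(=O)[C@@]24CO4 | intermediate
42 | CNP0272644.1 | C/C=C(/C)C(=O)O[C@H]1[C@@H]2[C@H](/C=C(/C)C3=CC(=O)[C@](C)(O3)[C@@H]1O)OC(=O)[C@@]2(O)CCl | target

**Totals**

Total: 31 steps. Longest linear sequence: 30 steps (steps 1–13 and 15–31 from diethyl L-tartrate); step 14 is a one-step side branch.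

**Steps most likely to fail**

Step 27 (Proposed new method). The excited cyclooctenone may relax by E/Z isomerisation or hydrogen abstraction faster than it adds to the alkyne, the diradical may close in the crossed sense, the tertiary alkynyl ether may lose ketene by retro-ene reaction, or the dienone product may be photolysed further. The fallback uses known chemistry and builds the rings by metathesis instead of ring expansion; it sets out from diene 28 and comes back at 36. Treatment of 28 with n-BuLi and then MeI, as in step 24, should give the acyclic 1-propynyl ether dienyne F1. A tandem ene–yne–ene ring-closing metathesis with second-generation Grubbs catalyst (alkynyl ethers are established enyne partners) should then close the five-membered cyclic enol ether between C2 and C3 and, from the resulting C4 carbene, the ten-membered ring onto the C6 vinyl group, giving the bicyclic silyl-protected dihydrofuranol F2. Bu4NF should give the diol F3, and Dess–Martin oxidation (C1 carbinol to the furanone carbonyl, lactol to lactone) should give 36.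

Step 23. Ring closure may be outrun by oligomerisation or catalyst decay, because one alkene sits next to the quaternary C10 and a bulky silyl ether. The fallback moves the metathesis to the free allylic alcohol and forms the lactol afterwards; it sets out from epoxy diol 26 and comes back at 29. Ring-closing metathesis of 26, whose free C6 allylic hydroxyl speeds carbene formation at that alkene, should give the cyclooctene epoxy diol F4. TEMPO/PhI(OAc)2 should then close the lactol on the ring to give the cyclooctene lactol F5, and Et3SiCl/imidazole should give 29.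

Step 21. Oxidation may run on from the lactol to the lactone before the diol is consumed. The fallback accepts full oxidation and reduces back; it sets out from 26 and comes back at 27. Excess TEMPO/PhI(OAc)2 should give the diene epoxy lactone F6, and i-Bu2AlH at −78 °C should reduce it to 27.

**Further compounds**

F1 | step 27 | acyclic 1-propynyl ether dienyne (28 with C10–O–C≡C–CH3 in place of the dichlorovinyl ether) | C=CC(O[Si](C)(C)C(C)(C)C)[C@](C)(OC#CC)[C@H](OCc1ccc(OC)cc1)[C@@H](OCc1ccc(OC)c(OC)c1)[C@@H]2[C@H](C=C)OC(O[Si](CC)(CC)CC)[C@@]23CO3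
F2 | step 27 | bicyclic silyl-protected dihydrofuranol (ten-membered ring with C2=C3 enol ether, C4=C5, C1–OTBS, lactol TES ether) | O(Cc1ccc(OC)c(OC)c1)[C@H]1[C@@H]2[C@H](/C=C(/C)C3=CC(O[Si](C)(C)C(C)(C)C)[C@](C)(O3)[C@@H]1OCc1ccc(OC)cc1)OC(O[Si](CC)(CC)CC)[C@@]24CO4
F3 | step 27 | diol of F2 (C1 carbinol and C12 lactol free) | O(Cc1ccc(OC)c(OC)c1)[C@H]1[C@@H]2[C@H](/C=C(/C)C3=CC(O)[C@](C)(O3)[C@@H]1OCc1ccc(OC)cc1)OC(O)[C@@]24CO4
F4 | step 23 | cyclooctene epoxy diol (C6–OH and C12–OH free, C1–OTBS, C10 dichlorovinyl ether) | O(Cc1ccc(OC)c(OC)c1)[C@H]1[C@@H]([C@@]2(CO)CO2)[C@@H](O)/C=C\C(O[Si](C)(C)C(C)(C)C)[C@](C)(O/C(Cl)=C\Cl)[C@@H]1OCc1ccc(OC)cc1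
F5 | step 23 | cyclooctene lactol (29 without the TES group) | O(Cc1ccc(OC)c(OC)c1)[C@H]1[C@@H]2[C@H](/C=C\C(O[Si](C)(C)C(C)(C)C)[C@](C)(O/C(Cl)=C\Cl)[C@@H]1OCc1ccc(OC)cc1)OC(O)[C@@]23CO3
F6 | step 21 | diene epoxy lactone (27 with C12 as lactone carbonyl) | C=CC(O[Si](C)(C)C(C)(C)C)[C@](C)(O/C(Cl)=C\Cl)[C@H](OCc1ccc(OC)cc1)[C@@H](OCc1ccc(OC)c(OC)c1)[C@@H]2[C@H](C=C)OC(=O)[C@@]23CO3
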